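Running for E means choosing among set-ups, and the reckoning here follows how fast the rate fades at the level of G each vessel holds.

| flask | X | Z | G | remark | time |
|---|---|---|---|---|---|
| midnight | 0.40 M | 0.40 M | 1 M | run made earlier |  |
| dawn | 0.20 M | 0.20 M | 1 M | run made earlier |  |
| spring | 0.30 M | 0.30 M | 1 M | run made earlier |  |
| noon | 0.40 M | 0.40 M | 0.50 M | run made earlier |  |
| teal | 0.40 M | 0.40 M | 1.00 M | a single well-mixed tank run continuously and read at steady state, 10 min in it on average |  |
| blue | 0.40 M | 0.40 M | 1.00 M | a closed flask charged with all of it at once and left for 10 min | 10 min |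
| red | 0.40 M | 0.40 M | 1.00 M | a single well-mixed tank run continuously and read at steady state, 50.0 min in it on average |  |
| green | 0.40 M | 0.40 M | 1.00 M (fed, over 8.00 min) | a stirred flask in which G is dosed at a steady rate over 8.00 min without added volume, worked up at 10 min | 10 min |

- midnight (time / min: E / %): 0.500: 2.1; 0.833: 3.6; 1.33: 5.4; 2.00: 8.4; 4.00: 12.7; 6.00: 16.3
- dawn (time / min: E / %): 0.833: 3.6; 1.33: 6.1; 2.00: 8.2; 4.00: 13.4; 6.00: 18.0; 10.0: 23.8
- spring (time / min: E / %): 0.667: 2.6; 2.00: 7.1; 4.00: 12.7; 5.00: 14.8; 8.00: 19.2; 10.0: 22.1
- noon (time / min: E / %): 0.833: 2.0; 1.50: 3.2; 3.00: 7.2; 5.00: 7.9; 10.0: 13.8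

(standard deviation of a reading: 0.5 percentage points)

- the set-up with the highest amount of E at the outlet or at the end, in percent of the X and Z together put in ("none" if the first two lie within 2 percentage points) (teal / blue / red / green / none)
- amount of E at the outlet or at the end, in percent of the X and Z together put in, teal
- amount of E at the outlet or at the end, in percent of the X and Z together put in, blue
- amount of E at the outlet or at the end, in percent of the X and Z together put in, red
- amount of E at the outlet or at the end, in percent of the X and Z together put in, green

- G is single-handed; X and Z are mirror images of each other, charged as a racemate, each of them at the stated concentration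
- the stated concentrations are those of everything mixed, before any reaction; amounts are the same in each set-up
- the feed brings no volume worth counting
- the earlier runs were made in a closed, stirred flask
- the handed part of G does not stay in what it makes, so the products of the two hands are mirror images too

Read midnight against noon: the same substrate, but G at 1 M and 0.50 M. Early slope over late slope is 2.40 for midnight, around 5.00 min, and 2.03 for noon, around 7.50 min. As a steady fall per minute these readings give 0.175 min⁻¹ and 0.0947 min⁻¹, about twice for twice the G, so the fall looks second-order in G.

Hence the fade number 0.278 L mol⁻¹ min⁻¹: that slope ratio less one, per minute and per M of G charged, averaged over both runs. It lumps together whatever lowers the rate, the loss of X as well as the loss of G. The first noon slope reads 0.0960 L mol⁻¹ min⁻¹ as the rate constant for E.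

My own reckoning, which counts the whole fade as loss of G: at the charge, the fade is 0.278 min⁻¹. In red, feed balancing fade gives G of 0.235 M, where the fade is 0.0653 min⁻¹, slower than at the charge. Treating Z as untouched, E in red reckons to 26.5 %. The spring run, with X at 0.30 M, reads 22.1 % at 10.0 min; taken as a stand-in for blue, that reading puts red ahead by 4.4 percentage points in this reckoning, over the margin of 2 points.

The forecast differs. It reasons that “G must also decay on its own”, gives teal 16 %, blue 21.7 %, red 22.3 % and green 16.7 %, and answers none.

The flask gives teal 17.4 %, blue 21.8 %, red 31.2 % and green 17.5 %; the best is red.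

    G + X → E (k = 0.00160 L mol⁻¹ s⁻¹)
    G + Z → Q (k = 7.10 × 10⁻⁴ L mol⁻¹ s⁻¹)
    X ⇌ Z (k = 0.0200 s⁻¹)
    2 G → D (k = 9.60 × 10⁻⁴ L mol⁻¹ s⁻¹)
    G ⇌ J (K = 1.30, k = 1.40 × 10⁻⁴ s⁻¹)

Red holds X at 27.4 % and Z at 27.5 % of the X and Z together charged, with G at 0.238 M beside the 0.235 M from the fade number. For teal, with 10 min in the tank on average, the fade number gives G of 0.446 M. That G, times 0.0960 L mol⁻¹ min⁻¹, the average stay and the X of 37.2 % of the X and Z together charged at the teal outlet, gives E of 15.9 %, against 17.4 % in teal.

The readings are calculated for an exercise; noise was put on by code.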